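Late in the south-east run, which is the very flask I am asked about, the target stands still: from 25.0 h to 72.0 h it stays between 14.5 % and 15.2 %, with a reading scatter of 0.3 percentage points, while the solid substrate holds near 44.2 %.

common to all: free catalyst 0.76 mM
- south-east: solid substrate 1 M; second substrate 1 M; the very flask that is asked about, followed so far
- flask: solid substrate 1.0 M; second substrate 1.00 M; time 3.0 d

south-east run (percent of the solid substrate charged)

| time / h | target / % | solid substrate / % |
|---|---|---|
| 5.00 | 5.2 | 59.9 |
| 15.0 | 13.3 | 46.1 |
| 25.0 | 14.8 | 44.3 |
| 40.0 | 15.2 | 43.8 |
| 60.0 | 14.5 | 44.5 |
| 72.0 | 14.9 | 44.2 |

(standard deviation of a reading: 0.3 percentage points)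

- alpha: at 3.0 d take out 90 % of the target then present, then wait 3.0 d
- eta: change nothing and wait 3.0 d more
- zeta: at 3.0 d add free catalyst, 100 % of the amount charged, then wait 3.0 d

- solid, in amounts per volume of the solution: solid substrate
- target that was removed still counts
- at the start none of the solid substrate is in solution
- additions bring no volume worth counting

- target, in percent of the solid substrate first charged, at 3.0 d
- the option that brings most further target ("none" if no option brings more than 2 percentage points) (alpha / eta / zeta / none)
- target present, with what was taken out counted in, in percent of the solid substrate first charged, after alpha
- target present, with what was taken out counted in, in percent of the solid substrate first charged, after zeta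

My first question is whether this flask has run short of solid substrate. At 72.0 h the balance leaves 40.9 % dissolved but not converted, so with the solid there is 85.1 % in reserve, more than the target made so far, and the answer is no.

My second question is what stopped the target, and one run cannot prove it; my own judgement is that the catalyst has stopped working. So I carry the turnover number N, the c(target) of the plateau over the c(free catalyst) charged, which reads 196 here.

My third question is which option pays. On my reckoning, taking out target brings nothing and alpha stays at 14.9 %, whereas a second charge of free catalyst buys N turnovers again, so zeta reaches 29.8 %.

The forecast differs from me. It starts from “There are two possible causes: equilibrium or catalyst death.” and takes equilibrium, giving 14.9 % now, 26.4 % after alpha, 15 % after zeta, and alpha as best.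

The flask gives 14.8 % now, 14.8 % after alpha and 32.7 % after zeta, so zeta is best, with a gain of 18 points against 0 points for alpha.

    starting material + free catalyst ⇌ catalyst intermediate A (K = 1.50 /M, k = 4.40 /M/s)
    catalyst intermediate A → free catalyst + target (k = 0.0460 /s)
    second substrate + free catalyst ⇌ catalyst intermediate B (K = 100 /M, k = 0.360 /M/s)
    catalyst intermediate B → free catalyst + second product (k = 0.120 /s)
    free catalyst → spent catalyst (k = 1.10 × 10⁻⁴ /s)
    solid substrate ⇌ starting material, rate k6*(cs6 - [starting material]) while solid is left; crystals form when [starting material] > cs6 (solubility = 0.410 M, k = 1.40 × 10⁻⁴ /s)

At 72.0 h this flask holds spent catalyst at >99.9 % of the catalyst charged, beside starting material at 41.0 % of the solid substrate charged. The added catalyst of zeta made 235 turnovers to target, more than N. The neighbour flask is charged with 0.190 mM of free catalyst, and N puts its target at 3.72 %. At 72.0 h the neighbour flask holds spent catalyst at >99.9 % of its catalyst charged, and its target stands at 3.98 %.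

(The numbers in the tables are simulated on assumed constants; scatter was added.)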